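- The constants I can have before the result are read from the earlier runs, and I treat the flask as a first-order system whose rate constant decays.

| flask | L | Z | remark | time |
|---|---|---|---|---|
| violet | 5.8 mM (fed, over 25 min) | 50 µM | run made earlier; the fed solution adds 0.20 times the starting volume |  |
| ochre | 42 mM (fed, over 25 min) | 50 µM | run made earlier; the fed solution adds 0.20 times the starting volume |  |
| grey | 10 mM (fed, over 25 min) | 40 µM | run made earlier; the fed solution adds 0.20 times the starting volume |  |
| Tuesday's | 5.0 mM (fed, over 15 min) | 50 µM | the fed solution adds 0.20 times the starting volume | 8.0 h |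
| Wednesday's | 10 mM (fed, over 25 min) | 12 µM | the fed solution adds 0.20 times the starting volume | 8.0 h |
| Thursday's | 10 mM (fed, over 25 min) | 50 µM | the fed solution adds 0.20 times the starting volume | 8.0 h |
| Sunday's | 10 mM (fed, over 50 min) | 100 µM | the fed solution adds 0.20 times the starting volume | 8.0 h |
| Saturday's | 30 mM (fed, over 25 min) | 25 µM | the fed solution adds 0.20 times the starting volume | 8.0 h |
| Friday's | 6.0 mM (fed, over 80 min) | 200 µM | the fed solution adds 0.20 times the starting volume | 8.0 h |

| run | time / h | D / % |
|---|---|---|
| violet | 1.33 | 38.8 |
| violet | 2.50 | 50.0 |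
| violet | 4.00 | 49.9 |
| violet | 5.00 | 51.7 |
| violet | 6.00 | 52.8 |
| violet | 8.00 | 48.9 |
| ochre | 0.667 | 21.9 |
| ochre | 1.00 | 31.5 |
| ochre | 2.00 | 42.6 |
| ochre | 3.00 | 46.8 |
| ochre | 5.00 | 50.4 |
| ochre | 8.00 | 50.5 |
| grey | 0.667 | 21.3 |
| grey | 1.33 | 35.6 |
| grey | 2.50 | 43.3 |
| grey | 4.00 | 46.3 |
| grey | 8.00 | 45.9 |

(each reading ± 1 percentage point)

- amounts are per litre of the starting volume; all of the dose is in the solution fed

- the flasks by amount of D, in percent of the L charged, highest first, at 8.0 h (Tuesday's / Wednesday's / Thursday's / Sunday's / Saturday's / Friday's)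
- the same order at 30 h (Tuesday's / Wednesday's / Thursday's / Sunday's / Saturday's / Friday's)
- the amount of D, in percent of the L charged of the flask you put first, at 8.0 h
- the amount of D, in percent of the L charged of the flask you put last, at 8.0 h

- Ochre ends at 50.5 % with L at 42 mM, while violet, with the same Z and dosing time but L at 5.8 mM, reads between 48.9 % and 52.8 % from 2.50 h on. Within the scatter of these two runs the percent reached does not follow the charge, so I take L as pseudo-first-order, with a rate constant that dies away.
- I call the stall exponent S the natural log of one over the fraction of the L charged that is not in D at the plateau, which in this picture is the time integral of that rate constant; ochre's last reading gives S = 0.703.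
- Grey, with Z at 40 µM, gives 0.614, a ratio to S of 0.873 against 0.894 for the square root of the Z ratio, so I let S follow the root of Z.
- The ochre readings show the gap to S shrinking between 1.00 h and 3.00 h with a time constant τ of 1.33 h. Since 8.0 h is 6.02 such constants, I expect the same order at 30 h.
- The root of Z by itself gives Friday's 75.5 %, and this is the weak link, because the middle of Friday's feed comes 0.458 h later than ochre's, a shift of a third of τ.
- I reforge it by also multiplying S by the exponential of minus that shift over τ, and D is then one minus the exponential of minus the scaled S.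
- My reckoning gives Friday's 63.1 %, Sunday's 57.3 %, Tuesday's 52.7 %, Thursday's 50.5 %, Saturday's 39.2 % and Wednesday's 29.1 %.
- The forecast, which says “L fed late meets less active species”, commits to Friday's > Sunday's > Tuesday's > Thursday's > Saturday's > Wednesday's at the first time and Friday's > Sunday's > Tuesday's > Thursday's > Saturday's > Wednesday's at the second. It puts the top at 60 % (55 % to 65 %) and the low at 29 % (25 % to 33 %), so its order is mine, while its top lies below my 63.1 %.
- The flasks give Friday's > Sunday's > Tuesday's > Thursday's > Saturday's > Wednesday's at the first time and Friday's > Sunday's > Tuesday's > Thursday's > Saturday's > Wednesday's at the second, with top 62.5 % and low 29.4 %, so the forecast's order stands and both of these values lie inside its ranges.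

    L + Q → D + Q, rate k1*[Q]*[L] (k = 19900 L mol⁻¹ s⁻¹)
    2 Q → X (k = 1.70 × 10⁸ L mol⁻¹ s⁻¹)
    2 L → G (k = 7.29 × 10⁻⁵ L mol⁻¹ s⁻¹)
    L + E → Q + D (k = 1.62 × 10⁶ L mol⁻¹ s⁻¹)
    Z → 2 E (k = 5.30 × 10⁻⁴ s⁻¹)

- On Friday's, the scaled S gave 63.1 % against the 62.5 % found, and on Wednesday's 29.1 % against 29.4 %. A further flask is like Wednesday's but holds Z at 0.0072 mM; its dosing time matches ochre's, so the shift is nil and the root of the Z ratio scales S to 0.267, which gives 23.4 %. That flask gives 23.6 % of D at 8.00 h, with 74.3 % of the L charged still there and Z at 0 % of its charge.

The data were generated by integration for an exercise, noise included.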